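**Plan**

Numbering: labdane numbering for the decalin (C1–C10; C17 on C8, C18 α and C19 β on C4, C20 on C10); the chain is C11–C16 counted from C9, C16 being the butenolide carbon bonded to the ring oxygen.
Cuts: the lactone O–C16 bond and the bond from C16 to the methyl-bearing butenolide carbon (coupling–lactonisation); C14–C15 and C13–CH3 (carboalumination–alkynylation); C11–C12 (Wittig); C9–C10 (lactone enolate Claisen); C9–C11, C6–C7 and C5–C6 (allyllithium formylation, allylboration, carbonylation); C4–C19 (Birch methylation).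
Forward order: ring A comes from an arene by dearomatisation, ring B is closed by ring contraction of a δ-lactone hung on C6, the C8 and C6 hydroxyls follow, the chain is grown from C11 to C16, and the butenolide is made last.
Feature used: ring A carries the quaternary C4 (CH3 and CH2OH) between C5 and the methyl-bearing C10, which is the 1-carboxy-2-oxy-3-methyl pattern of 2-methoxy-3-methylbenzoic acid (carboxyl carbon = C18, methoxy carbon = C5, methyl carbon = C10).
Stereochemistry: C4 from the prolinol auxiliary in the Birch methylation; a temporary C6 carbinol from a diisopinocampheylborane reagent, passed on to C10 by the suprafacial [3,3] shift; C9 by kinetic protonation; C8, C5 and C6 by α-face attack on the bicycle; 13E by syn-carboalumination and the Z-ylidene by anti-oxymetalation.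

Key step: step 2

Assumption: the potassium enolate 5 is methylated on the face away from the methoxymethyl arm of the auxiliary, whose enantiomer is chosen to deliver the (R)-configured quaternary carbon of 6 (C4 of the target).
Abbreviations: TIPS = tri(propan-2-yl)silyl; TES = triethylsilyl; Ipc = isopinocampheyl.

**Route**

Step 1
Reactants: 1 2-methoxy-3-methylbenzoic acid; 2 2-(methoxymethyl)pyrrolidine (enantiomer giving the 1R configuration of 6 in step 2)
Product: 4 [2-(methoxymethyl)pyrrolidin-1-yl](2-methoxy-3-methylphenyl)methanone, via acid chloride 3 (not isolated)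
Conditions: (COCl)2, cat. DMF, CH2Cl2, 0 → 23 °C; then 2, Et3N, CH2Cl2, 0 → 23 °C
Reagents that add atoms: none
Why: Oxalyl chloride with catalytic DMF converts the ortho-substituted acid into its chloride, which acylates the secondary amine in the presence of Et3N without touching the auxiliary stereocenter (acid chloride amidation).

Step 2
Reactants: 4 [2-(methoxymethyl)pyrrolidin-1-yl](2-methoxy-3-methylphenyl)methanone
Product: 6 [(1R)-2-methoxy-1,3-dimethylcyclohexa-2,5-dien-1-yl][2-(methoxymethyl)pyrrolidin-1-yl]methanone, via potassium amide enolate 5 (not isolated)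
Conditions: K (2.2 equiv), t-BuOH (1.0 equiv), NH3(l)–THF, −78 °C; then MeI, −78 → 23 °C
Reagents that add atoms: iodomethane, CI
Why: Potassium in ammonia transfers two electrons to the benzamide ring and tert-butanol protonates the carbon para to the carboxamide (C1), which leaves the potassium amide enolate 5 at the ipso carbon (C4), and iodomethane then alkylates this carbon to form the C4–C19 bond of the 2,5-diene 6. The closest known reaction type is the asymmetric Birch reduction–alkylation of 2-methoxybenzamides of 2-(methoxymethyl)pyrrolidine. No ring is closed, since ring A is the former arene and only one exocyclic C–C bond is made. The new stereocenter C4 is controlled by the auxiliary, because the enolate oxygen and the methoxymethyl oxygen hold potassium and the electrophile enters on the enolate face away from that arm. The step needs 1,4-reduction and C-alkylation at the ipso carbon, and the carboxamide secures both by stabilising negative charge at C4 and C1, while the single equivalent of tert-butanol prevents protonation of the enolate. The methoxy group ends on the C5=C10 enol ether, a masked C5 ketone that keeps the C10 methyl in place.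

Step 3
Reactants: 6 [(1R)-2-methoxy-1,3-dimethylcyclohexa-2,5-dien-1-yl][2-(methoxymethyl)pyrrolidin-1-yl]methanone
Product: 7 [(1S)-2-methoxy-1,3-dimethylcyclohexa-2,5-dien-1-yl]methanol
Conditions: LiN(i-Pr)2 (4 equiv), H3N·BH3 (4.2 equiv), THF, 0 °C; then 6, 23 → 50 °C; 2 M NaOH work-up
Reagents that add atoms: none
Why: LiH2NBH3 is a small, strongly nucleophilic hydride that reduces hindered tertiary amides, α-quaternary ones included, to primary alcohols through C–N cleavage of the hemiaminal (amide-to-alcohol reduction), while the enol ether and the alkenes are inert and C4, having no hydrogen, cannot epimerise.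

Step 4
Reactants: 7 [(1S)-2-methoxy-1,3-dimethylcyclohexa-2,5-dien-1-yl]methanol
Product: 8 {[(1S)-2-methoxy-1,3-dimethylcyclohexa-2,5-dien-1-yl]methoxy}tri(propan-2-yl)silane
Conditions: i-Pr3SiOTf (1.2 equiv), 2,6-lutidine, CH2Cl2, −78 → 0 °C
Reagents that add atoms: tri(propan-2-yl)silyl trifluoromethanesulfonate, CC(C)[Si](OS(=O)(=O)C(F)(F)F)(C(C)C)C(C)C
Why: A silyl triflate with 2,6-lutidine silylates the neopentyl alcohol quickly at low temperature, and the buffered medium spares the acid-labile enol ether (silyl ether protection).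

Step 5
Reactants: 8 {[(1S)-2-methoxy-1,3-dimethylcyclohexa-2,5-dien-1-yl]methoxy}tri(propan-2-yl)silane
Product: 10 (2S)-2,6-dimethyl-2-[(TIPS-oxy)methyl]cyclohexan-1-one as a mixture of C6 epimers, via saturated enol ether 9 (not isolated)
Conditions: H2 (1 atm), RhCl(PPh3)3 (5 mol%), THF, 23 °C; then 1 M HCl, THF–H2O, 23 °C
Reagents that add atoms: water, O
Why: RhCl(PPh3)3 hydrogenates the cis-disubstituted C2=C3 bond but not the tetrasubstituted enol ether, after which aqueous acid hydrolyses the enol ether to the C5 ketone (homogeneous hydrogenation, enol ether hydrolysis); the configuration at C10 is irrelevant because this carbon becomes sp2 in step 6.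

Step 6
Reactants: 10 (2S)-2,6-dimethyl-2-[(TIPS-oxy)methyl]cyclohexan-1-one
Product: 11 (6S)-2,6-dimethyl-6-[(TIPS-oxy)methyl]cyclohex-1-en-1-yl trifluoromethanesulfonate
Conditions: KN(SiMe3)2 (1.3 equiv), THF, −78 °C; then PhNTf2, −78 → 0 °C; aq. NH4Cl
Reagents that add atoms: N-phenylbis(trifluoromethanesulfonimide), O=S(=O)(N(c1ccccc1)S(=O)(=O)C(F)(F)F)C(F)(F)F
Why: Because C4 is quaternary the ketone can enolise only towards C10, so O-sulfonylation of the potassium enolate gives one tetrasubstituted enol triflate (enol triflate formation).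

Step 7
Reactants: 11 (6S)-2,6-dimethyl-6-[(TIPS-oxy)methyl]cyclohex-1-en-1-yl trifluoromethanesulfonate
Product: 12 (6R)-2,6-dimethyl-6-[(TIPS-oxy)methyl]cyclohex-1-ene-1-carbaldehyde
Conditions: Pd(PPh3)4 (5 mol%), LiCl (3 equiv), CO (1 atm), Bu3SnH (slow addition), THF, 50 °C
Reagents that add atoms: carbon monoxide, [C-]#[O+]
Why: Oxidative addition of zerovalent palladium to the enol triflate, CO insertion and hydride transfer from Bu3SnH to the acylpalladium give the enal with C6 in place (palladium-catalysed reductive carbonylation), slow stannane addition under CO suppressing direct reduction.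

Step 8
Reactants: 12 (6R)-2,6-dimethyl-6-[(TIPS-oxy)methyl]cyclohex-1-ene-1-carbaldehyde
Product: 13 (1S)-1-{(6R)-2,6-dimethyl-6-[(TIPS-oxy)methyl]cyclohex-1-en-1-yl}-3-methylbut-3-en-1-ol
Conditions: (−)-Ipc2BOMe [from (+)-α-pinene], methallylmagnesium chloride, Et2O, −78 → 23 °C; then 12, −78 → −20 °C; then 3 M NaOH, 30% H2O2
Reagents that add atoms: methallylmagnesium chloride, CC(=C)C[Mg]Cl
Why: The allylborane adds through a closed chair transition state in which the isopinocampheyl groups decide the aldehyde face (asymmetric allylboration), so the C6 carbinol is set as (S) by the reagent and not by the remote C4 center.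

Step 9
Reactants: 13 (1S)-1-{(6R)-2,6-dimethyl-6-[(TIPS-oxy)methyl]cyclohex-1-en-1-yl}-3-methylbut-3-en-1-ol
Product: 15 (6S)-6-{(6R)-2,6-dimethyl-6-[(TIPS-oxy)methyl]cyclohex-1-en-1-yl}-4-methylideneoxan-2-ol (lactol), via dilithio derivative 14 (not isolated)
Conditions: n-BuLi (2.3 equiv), TMEDA (2.3 equiv), Et2O–hexane, 0 → 23 °C; then DMF, −78 → 0 °C; aq. NH4Cl
Reagents that add atoms: N,N-dimethylformamide, CN(C)C=O
Why: After O-deprotonation a second equivalent of n-BuLi·TMEDA removes a methyl proton of the 2-methylallyl group, as in the known dilithiation of 3-methylbut-3-en-1-ol, to give a 2-substituted allyllithium whose two CH2 termini are equivalent, so formylation can give only one β,γ-unsaturated aldehyde (C9–C11 bond), which closes to the lactol (alkoxide-directed allylic lithiation and formylation).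

Step 10
Reactants: 15 (6S)-6-{(6R)-2,6-dimethyl-6-[(TIPS-oxy)methyl]cyclohex-1-en-1-yl}-4-methylideneoxan-2-ol
Product: 16 (6S)-6-{(6R)-2,6-dimethyl-6-[(TIPS-oxy)methyl]cyclohex-1-en-1-yl}-4-methylideneoxan-2-one
Conditions: TEMPO (10 mol%), PhI(OAc)2 (1.2 equiv), CH2Cl2, 23 °C
Reagents that add atoms: none
Why: The oxoammonium salt from TEMPO oxidises the lactol to the δ-lactone under almost neutral conditions, so the exocyclic alkene is not drawn into conjugation (TEMPO–PhI(OAc)2 oxidation).

Step 11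
Reactants: 16 (6S)-6-{(6R)-2,6-dimethyl-6-[(TIPS-oxy)methyl]cyclohex-1-en-1-yl}-4-methylideneoxan-2-one
Product: 19 4β,10β-dimethyl-8-methylidene-4α-[(TIPS-oxy)methyl]decal-5-ene-9α-carboxylic acid (9β-H), via silyl ketene acetal 17 (not isolated), via trimethylsilyl ester 18 (not isolated)
Conditions: LiN(i-Pr)2 (1.3 equiv), Me3SiCl–Et3N, THF, −78 °C; then toluene, 110 °C; then 1 M HCl work-up
Reagents that add atoms: none
Why: The lactone silyl ketene acetal undergoes an Ireland–Claisen rearrangement through the boat transition state enforced by the six-membered lactone, which breaks C6–O, forms C9–C10 and so closes ring B with a C5=C6 bond; the shift is suprafacial, so the (6S) carbinol places C9 on the α-face of C10 (C20 β), while the boat geometry leaves the carboxyl trans to C20 (9α), which step 12 corrects.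

Step 12
Reactants: 19 4β,10β-dimethyl-8-methylidene-4α-[(TIPS-oxy)methyl]decal-5-ene-9α-carboxylic acid
Product: 21 4β,10β-dimethyl-8-methylidene-4α-[(TIPS-oxy)methyl]decal-5-ene-9β-carboxylic acid (9α-H), via dilithium dienediolate 20 (not isolated)
Conditions: LiN(i-Pr)2 (3 equiv), THF–DMPU, −78 → 0 °C; then AcOH in THF, −78 °C
Reagents that add atoms: none
Why: A second deprotonation at the doubly activated C9–H gives the dienediolate, and kinetic protonation at the α-carbon from the face opposite the pseudoaxial C10 methyl returns the β,γ-unsaturated acid with 9α-H (deconjugative α-protonation of a dienolate).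

Step 13
Reactants: 21 4β,10β-dimethyl-8-methylidene-4α-[(TIPS-oxy)methyl]decal-5-ene-9β-carboxylic acid
Product: 22 8α-hydroxy-4β,8β,10β-trimethyl-4α-[(TIPS-oxy)methyl]decal-5-ene-9β-carboxylic acid
Conditions: Co(acac)2 (20 mol%), PhSiH3 (2 equiv), O2 (1 atm), THF, 23 °C
Reagents that add atoms: dioxygen, O=O
Why: Hydrogen atom transfer from a cobalt hydride to the terminal CH2 of the 1,1-disubstituted alkene gives the tertiary C8 radical, which takes up O2 on the α-face away from the 1,3-related C10 methyl to give the 8α-alcohol with C17 as β-methyl, the hindered trisubstituted C5=C6 bond being left alone (Mukaiyama hydration).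

Step 14
Reactants: 22 8α-hydroxy-4β,8β,10β-trimethyl-4α-[(TIPS-oxy)methyl]decal-5-ene-9β-carboxylic acid
Product: 23 9β-(hydroxymethyl)-4β,8β,10β-trimethyl-4α-[(TIPS-oxy)methyl]-5α-decalin-6α,8α-diol
Conditions: BH3·THF (6 equiv), THF, 0 → 40 °C; then 3 M NaOH, 30% H2O2, 0 → 23 °C
Reagents that add atoms: hydrogen peroxide, OO
Why: Borane reduces the carboxylic acid to the C11 alcohol and adds syn to the C5=C6 bond from the α-face, the β-face being shielded by the axial methyls on C4, C8 and C10, with boron on the less substituted C6, so that oxidation with retention gives the 5α-H trans-decalin and the 6α-alcohol (hydroboration–oxidation).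

Step 15
Reactants: 23 9β-(hydroxymethyl)-4β,8β,10β-trimethyl-4α-[(TIPS-oxy)methyl]-5α-decalin-6α,8α-diol
Product: 24 6α,8α-dihydroxy-4β,8β,10β-trimethyl-4α-[(TIPS-oxy)methyl]-5α-decalin-9β-carbaldehyde
Conditions: TEMPO (10 mol%), PhI(OAc)2 (1.1 equiv), CH2Cl2, 0 → 23 °C
Reagents that add atoms: none
Why: The TEMPO-derived oxoammonium ion oxidises the primary C11 alcohol much faster than the hindered secondary C6 alcohol, cannot oxidise the tertiary one, and stops at the aldehyde in the absence of water (chemoselective TEMPO oxidation).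

Step 16
Reactants: 24 6α,8α-dihydroxy-4β,8β,10β-trimethyl-4α-[(TIPS-oxy)methyl]-5α-decalin-9β-carbaldehyde
Product: 25 6α,8α-bis(TES-oxy)-4β,8β,10β-trimethyl-4α-[(TIPS-oxy)methyl]-5α-decalin-9β-carbaldehyde
Conditions: Et3SiOTf (3 equiv), 2,6-lutidine, CH2Cl2, −78 → 0 °C
Reagents that add atoms: triethylsilyl trifluoromethanesulfonate, CC[Si](CC)(CC)OS(=O)(=O)C(F)(F)F
Why: Et3SiOTf is reactive enough to silylate the secondary and the tertiary alcohol, which removes the acidic protons and the retro-aldol pathway before the basic steps that follow (silyl ether protection).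

Step 17
Reactants: 25 6α,8α-bis(TES-oxy)-4β,8β,10β-trimethyl-4α-[(TIPS-oxy)methyl]-5α-decalin-9β-carbaldehyde
Product: 26 (E)-4-{6α,8α-bis(TES-oxy)-4β,8β,10β-trimethyl-4α-[(TIPS-oxy)methyl]-5α-decalin-9β-yl}but-3-en-2-one
Conditions: Ph3P=CHC(O)CH3 (3 equiv), toluene, 100 °C
Reagents that add atoms: 1-(triphenylphosphoranylidene)propan-2-one, CC(=O)C=P(c1ccccc1)(c1ccccc1)c1ccccc1
Why: The stabilised ylide reacts with the hindered aldehyde on heating to give the (E)-enone and the C11–C12 bond without added base, so the C9 center next to the carbonyl is not epimerised (Wittig reaction).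

Step 18
Reactants: 26 (E)-4-{6α,8α-bis(TES-oxy)-4β,8β,10β-trimethyl-4α-[(TIPS-oxy)methyl]-5α-decalin-9β-yl}but-3-en-2-one
Product: 27 4-{6α,8α-bis(TES-oxy)-4β,8β,10β-trimethyl-4α-[(TIPS-oxy)methyl]-5α-decalin-9β-yl}butan-2-one
Conditions: H2 (1 atm), 10% Pd/C, EtOAc, 23 °C
Reagents that add atoms: none
Why: The conjugated disubstituted C11=C12 bond is the only alkene in the molecule and is saturated over Pd/C without reduction of the ketone (catalytic hydrogenation).

Step 19
Reactants: 27 4-{6α,8α-bis(TES-oxy)-4β,8β,10β-trimethyl-4α-[(TIPS-oxy)methyl]-5α-decalin-9β-yl}butan-2-one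
Product: 29 9β-(but-3-yn-1-yl)-6α,8α-bis(TES-oxy)-4β,8β,10β-trimethyl-4α-[(TIPS-oxy)methyl]-5α-decalin, via enol phosphate 28 (not isolated)
Conditions: LiN(i-Pr)2 (1.1 equiv), THF, −78 °C; ClP(O)(OEt)2, −78 → 23 °C; then LiN(i-Pr)2 (2.3 equiv), −78 → 23 °C; aq. NH4Cl
Reagents that add atoms: none
Why: Kinetic deprotonation of the methyl ketone at the methyl group, O-phosphorylation and base-induced elimination of the enol phosphate give the terminal alkyne C13≡C14 (ketone-to-alkyne conversion through an enol phosphate).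

Step 20
Reactants: 29 9β-(but-3-yn-1-yl)-6α,8α-bis(TES-oxy)-4β,8β,10β-trimethyl-4α-[(TIPS-oxy)methyl]-5α-decalin
Product: 31 9β-[(E)-3-methyl-6-(trimethylsilyl)hex-3-en-5-yn-1-yl]-6α,8α-bis(TES-oxy)-4β,8β,10β-trimethyl-4α-[(TIPS-oxy)methyl]-5α-decalin, via alkenylalane 30 (not isolated)
Conditions: AlMe3 (3 equiv), Cp2ZrCl2 (0.3 equiv), CH2Cl2, 0 → 23 °C; volatiles removed; then BrC≡CSiMe3, Pd(PPh3)4 (5 mol%), ZnCl2 (0.2 equiv), THF, 23 °C
Reagents that add atoms: trimethylaluminium, C[Al](C)C; (bromoethynyl)trimethylsilane, C[Si](C)(C)C#CBr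
Why: Zirconium-catalysed carboalumination adds methyl and aluminium syn across the terminal alkyne with methyl on C13, which fixes the 13E geometry, and the alkenylalane couples with the bromoalkyne under palladium catalysis with retention to form C14–C15 (carboalumination followed by alkenyl–alkynyl cross-coupling).

Step 21
Reactants: 31 9β-[(E)-3-methyl-6-(trimethylsilyl)hex-3-en-5-yn-1-yl]-6α,8α-bis(TES-oxy)-4β,8β,10β-trimethyl-4α-[(TIPS-oxy)methyl]-5α-decalin
Product: 32 4α-(hydroxymethyl)-9β-[(E)-3-methylhex-3-en-5-yn-1-yl]-4β,8β,10β-trimethyl-5α-decalin-6α,8α-diol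
Conditions: Bu4NF (6 equiv), THF, 23 → 45 °C
Reagents that add atoms: none
Why: Fluoride cleaves the C-silyl group of the alkyne and the three silyl ethers in one operation (fluoride desilylation).

Step 22
Reactants: 33 but-2-ynoic acid
Product: 34 (Z)-3-iodobut-2-enoic acid
Conditions: NaI (1.6 equiv), AcOH, 110 °C
Reagents that add atoms: sodium iodide, [Na+].[I-]
Why: Iodide adds to the β-carbon of the ynoic acid and protonation occurs anti, which gives the (Z)-β-iodo acid with iodine and carboxyl cis (hydroiodination of an alkynoic acid).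

Step 23
Reactants: 32 4α-(hydroxymethyl)-9β-[(E)-3-methylhex-3-en-5-yn-1-yl]-4β,8β,10β-trimethyl-5α-decalin-6α,8α-diol; 34 (Z)-3-iodobut-2-enoic acid
Product: 36 CNP0126806.1, via enynoic acid 35 (not isolated)
Conditions: Pd(PPh3)4 (5 mol%), CuI (10 mol%), Et3N (3 equiv), MeCN, 23 °C
Reagents that add atoms: none
Why: Sonogashira coupling at the vinyl iodide gives the (Z)-enynoic acid, whose carboxyl adds anti across the activated alkyne in a 5-exo-dig lactonisation to give the Z-ylidene butenolide without protection of the triol (tandem cross-coupling–lactonisation).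

**Compound list**

1 | 2-methoxy-3-methylbenzoic acid | COc1c(C)cccc1C(=O)O | starting material
2 | 2-(methoxymethyl)pyrrolidine (one enantiomer; the auxiliary is drawn without its configuration here and in 4–6) | COCC1CCCN1 | starting material
3 | 2-methoxy-3-methylbenzoyl chloride (formed in the flask) | COc1c(C)cccc1C(Cl)=O | intermediate
4 | [2-(methoxymethyl)pyrrolidin-1-yl](2-methoxy-3-methylphenyl)methanone | COCC1CCCN1C(=O)c1cccc(C)c1OC | intermediate
5 | potassium amide enolate of the 1,4-dihydroarene, enolate oxygen on the side of the ring methoxy group (formed in the flask) | COCC1CCCN1/C([O-])=C1\C=CCC(C)=C1OC.[K+] | intermediate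
6 | [(1R)-2-methoxy-1,3-dimethylcyclohexa-2,5-dien-1-yl][2-(methoxymethyl)pyrrolidin-1-yl]methanone | COCC1CCCN1C(=O)[C@]1(C)C=CCC(C)=C1OC | intermediate
7 | [(1S)-2-methoxy-1,3-dimethylcyclohexa-2,5-dien-1-yl]methanol | OC[C@]1(C)C=CCC(C)=C1OC | intermediate
8 | {[(1S)-2-methoxy-1,3-dimethylcyclohexa-2,5-dien-1-yl]methoxy}tri(propan-2-yl)silane | CC(C)[Si](OC[C@]1(C)C=CCC(C)=C1OC)(C(C)C)C(C)C | intermediate
9 | {[(1S)-2-methoxy-1,3-dimethylcyclohex-2-en-1-yl]methoxy}tri(propan-2-yl)silane (formed in the flask) | CC(C)[Si](OC[C@]1(C)CCCC(C)=C1OC)(C(C)C)C(C)C | intermediate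
10 | (2S)-2,6-dimethyl-2-[(TIPS-oxy)methyl]cyclohexan-1-one (C6 epimers) | CC(C)[Si](OC[C@]1(C)CCCC(C)C1=O)(C(C)C)C(C)C | intermediate
11 | (6S)-2,6-dimethyl-6-[(TIPS-oxy)methyl]cyclohex-1-en-1-yl trifluoromethanesulfonate | CC(C)[Si](OC[C@]1(C)CCCC(C)=C1OS(=O)(=O)C(F)(F)F)(C(C)C)C(C)C | intermediate
12 | (6R)-2,6-dimethyl-6-[(TIPS-oxy)methyl]cyclohex-1-ene-1-carbaldehyde | CC(C)[Si](OC[C@]1(C)CCCC(C)=C1C=O)(C(C)C)C(C)C | intermediate
13 | (1S)-1-{(6R)-2,6-dimethyl-6-[(TIPS-oxy)methyl]cyclohex-1-en-1-yl}-3-methylbut-3-en-1-ol | CC(C)[Si](OC[C@]1(C)CCCC(C)=C1[C@@H](O)CC(C)=C)(C(C)C)C(C)C | intermediate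
14 | dilithio derivative of 13: lithium alkoxide at C6 and allyllithium at the former methyl group (formed in the flask) | CC(C)[Si](OC[C@]1(C)CCCC(C)=C1[C@@H]([O-])CC(=C)[CH2-])(C(C)C)C(C)C.[Li+].[Li+] | intermediate
15 | (6S)-6-{(6R)-2,6-dimethyl-6-[(TIPS-oxy)methyl]cyclohex-1-en-1-yl}-4-methylideneoxan-2-ol (anomers) | CC(C)[Si](OC[C@]1(C)CCCC(C)=C1[C@@H]1CC(=C)CC(O)O1)(C(C)C)C(C)C | intermediate
16 | (6S)-6-{(6R)-2,6-dimethyl-6-[(TIPS-oxy)methyl]cyclohex-1-en-1-yl}-4-methylideneoxan-2-one | CC(C)[Si](OC[C@]1(C)CCCC(C)=C1[C@@H]1CC(=C)CC(=O)O1)(C(C)C)C(C)C | intermediate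
17 | trimethylsilyl ketene acetal of 16: 4-methylidene-6-(trimethylsilyloxy)-3,4-dihydro-2H-pyran carrying the ring A unit at C2 (formed in the flask) | CC(C)[Si](OC[C@]1(C)CCCC(C)=C1[C@@H]1CC(=C)C=C(O[Si](C)(C)C)O1)(C(C)C)C(C)C | intermediate
18 | trimethylsilyl ester of 19 (formed in the flask) | C[Si](C)(C)OC(=O)[C@H]1[C@@]2(C)CCC[C@@](C)(CO[Si](C(C)C)(C(C)C)C(C)C)C2=CCC1=C | intermediate
19 | 4β,10β-dimethyl-8-methylidene-4α-[(TIPS-oxy)methyl]decal-5-ene-9α-carboxylic acid (9β-H) | OC(=O)[C@H]1[C@@]2(C)CCC[C@@](C)(CO[Si](C(C)C)(C(C)C)C(C)C)C2=CCC1=C | intermediate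
20 | dilithium dienediolate of 19, C9 sp2 (formed in the flask) | [Li+].[Li+].[O-]C([O-])=C1[C@@]2(C)CCC[C@@](C)(CO[Si](C(C)C)(C(C)C)C(C)C)C2=CCC1=C | intermediate
21 | 4β,10β-dimethyl-8-methylidene-4α-[(TIPS-oxy)methyl]decal-5-ene-9β-carboxylic acid (9α-H) | OC(=O)[C@@H]1[C@@]2(C)CCC[C@@](C)(CO[Si](C(C)C)(C(C)C)C(C)C)C2=CCC1=C | intermediate
22 | 8α-hydroxy-4β,8β,10β-trimethyl-4α-[(TIPS-oxy)methyl]decal-5-ene-9β-carboxylic acid | OC(=O)[C@@H]1[C@@]2(C)CCC[C@@](C)(CO[Si](C(C)C)(C(C)C)C(C)C)C2=CC[C@@]1(C)O | intermediate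
23 | 9β-(hydroxymethyl)-4β,8β,10β-trimethyl-4α-[(TIPS-oxy)methyl]-5α-decalin-6α,8α-diol | OC[C@@H]1[C@@]2(C)CCC[C@@](C)(CO[Si](C(C)C)(C(C)C)C(C)C)[C@@H]2[C@@H](O)C[C@@]1(C)O | intermediate
24 | 6α,8α-dihydroxy-4β,8β,10β-trimethyl-4α-[(TIPS-oxy)methyl]-5α-decalin-9β-carbaldehyde | O=C[C@@H]1[C@@]2(C)CCC[C@@](C)(CO[Si](C(C)C)(C(C)C)C(C)C)[C@@H]2[C@@H](O)C[C@@]1(C)O | intermediate
25 | 6α,8α-bis(TES-oxy)-4β,8β,10β-trimethyl-4α-[(TIPS-oxy)methyl]-5α-decalin-9β-carbaldehyde | O=C[C@@H]1[C@@]2(C)CCC[C@@](C)(CO[Si](C(C)C)(C(C)C)C(C)C)[C@@H]2[C@@H](O[Si](CC)(CC)CC)C[C@@]1(C)O[Si](CC)(CC)CC | intermediate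
26 | (E)-4-{6α,8α-bis(TES-oxy)-4β,8β,10β-trimethyl-4α-[(TIPS-oxy)methyl]-5α-decalin-9β-yl}but-3-en-2-one | CC(=O)/C=C/[C@@H]1[C@@]2(C)CCC[C@@](C)(CO[Si](C(C)C)(C(C)C)C(C)C)[C@@H]2[C@@H](O[Si](CC)(CC)CC)C[C@@]1(C)O[Si](CC)(CC)CC | intermediate
27 | 4-{6α,8α-bis(TES-oxy)-4β,8β,10β-trimethyl-4α-[(TIPS-oxy)methyl]-5α-decalin-9β-yl}butan-2-one | CC(=O)CC[C@@H]1[C@@]2(C)CCC[C@@](C)(CO[Si](C(C)C)(C(C)C)C(C)C)[C@@H]2[C@@H](O[Si](CC)(CC)CC)C[C@@]1(C)O[Si](CC)(CC)CC | intermediate
28 | diethyl 4-(decalin-9β-yl)but-1-en-2-yl phosphate, decalin substituted as in 27 (formed in the flask) | C=C(OP(=O)(OCC)OCC)CC[C@@H]1[C@@]2(C)CCC[C@@](C)(CO[Si](C(C)C)(C(C)C)C(C)C)[C@@H]2[C@@H](O[Si](CC)(CC)CC)C[C@@]1(C)O[Si](CC)(CC)CC | intermediate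
29 | 9β-(but-3-yn-1-yl)-6α,8α-bis(TES-oxy)-4β,8β,10β-trimethyl-4α-[(TIPS-oxy)methyl]-5α-decalin | C#CCC[C@@H]1[C@@]2(C)CCC[C@@](C)(CO[Si](C(C)C)(C(C)C)C(C)C)[C@@H]2[C@@H](O[Si](CC)(CC)CC)C[C@@]1(C)O[Si](CC)(CC)CC | intermediate
30 | [(E)-4-(decalin-9β-yl)-2-methylbut-1-en-1-yl]dimethylalane, decalin substituted as in 29 (formed in the flask) | C[Al](C)/C=C(\C)CC[C@@H]1[C@@]2(C)CCC[C@@](C)(CO[Si](C(C)C)(C(C)C)C(C)C)[C@@H]2[C@@H](O[Si](CC)(CC)CC)C[C@@]1(C)O[Si](CC)(CC)CC | intermediate
31 | 9β-[(E)-3-methyl-6-(trimethylsilyl)hex-3-en-5-yn-1-yl]-6α,8α-bis(TES-oxy)-4β,8β,10β-trimethyl-4α-[(TIPS-oxy)methyl]-5α-decalin | C[Si](C)(C)C#C/C=C(\C)CC[C@@H]1[C@@]2(C)CCC[C@@](C)(CO[Si](C(C)C)(C(C)C)C(C)C)[C@@H]2[C@@H](O[Si](CC)(CC)CC)C[C@@]1(C)O[Si](CC)(CC)CC | intermediate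
32 | 4α-(hydroxymethyl)-9β-[(E)-3-methylhex-3-en-5-yn-1-yl]-4β,8β,10β-trimethyl-5α-decalin-6α,8α-diol | C#C/C=C(\C)CC[C@@H]1[C@@]2(C)CCC[C@@](C)(CO)[C@@H]2[C@@H](O)C[C@@]1(C)O | intermediate
33 | but-2-ynoic acid | CC#CC(=O)O | starting material
34 | (Z)-3-iodobut-2-enoic acid | C/C(I)=C/C(=O)O | intermediate
35 | (2Z,6E)-3,7-dimethyl-9-(decalin-9β-yl)nona-2,6-dien-4-ynoic acid, decalin substituted as in 32 (formed in the flask) | OC(=O)/C=C(/C)C#C/C=C(\C)CC[C@@H]1[C@@]2(C)CCC[C@@](C)(CO)[C@@H]2[C@@H](O)C[C@@]1(C)O | intermediate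
36 | CNP0126806.1: (5Z)-4-methyl-5-[(2E)-3-methyl-5-(decalin-9β-yl)pent-2-en-1-ylidene]furan-2(5H)-one with 4α-CH2OH, 4β,8β,10β-trimethyl, 6α,8α-diol, 5α-H | CC1=CC(=O)O/C1=C\C=C(/C)CC[C@@H]1[C@@]2(C)CCC[C@@](C)(CO)[C@@H]2[C@@H](O)C[C@@]1(C)O | target

**Count and risks**

Total step count: 23. Longest linear sequence: 22 (steps 1–21 and 23; step 22 makes the iodo acid).

Steps most likely to fail:

1. Step 9. The second lithiation may take place at an allylic position of ring A (C1 or the C20 methyl) or stop at the alkoxide, and the allyllithium may be quenched before it meets DMF. Fallback: the C7–C11 unit is brought in already oxygenated, at the cost of reagent control at C6. Aldehyde 12 is treated with the dilithio derivative of 3-methylbut-3-en-1-ol (n-BuLi, TMEDA), which should give the 3-methylidenepentane-1,5-diol F1 as both C6 epimers. TEMPO/PhI(OAc)2 then oxidises the primary alcohol and the lactol that forms, giving lactone 16 and its (6R)-lactone F2, which are separated by chromatography. The route continues from 16.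

2. Step 12. Protonation may occur at C17 and move the double bond into conjugation, or the two faces of C9 may not be told apart well. Fallback: C8 and C9 are set together by reductive opening of an epoxy ester. Acid 19 is methylated (MeI, K2CO3, DMF) and isomerised with DBU to the conjugated diene ester F3. BH3·THF then NaOH/H2O2 should hydroborate only the C5=C6 bond, from the α-face, to give the 6α-hydroxy ester F4. mCPBA epoxidises the remaining tetrasubstituted alkene on the α-face to give the 8α,9α-epoxy ester F5. SmI2 in THF–MeOH cleaves the C9–O bond, and the samarium enolate, shielded on the β-face by the axial methyls on C8 and C10, is protonated from the α-face to give the dihydroxy ester F6. LiAlH4 reduces F6 to triol 23, where the route is rejoined.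

3. Step 11. The congested boat transition state may make the rearrangement slow, so that desilylation or fragmentation of the ketene acetal wins. Fallback: ring B is closed by a cycloaddition, without chirality transfer from C6. Aldehyde 12 is methylenated (Ph3P=CH2, THF) to the vinylcyclohexene F7. Heating F7 with methyl buta-2,3-dienoate should give a Diels–Alder reaction at the α,β-bond of the allenic ester, which forms C7–C8 and C9–C10 and gives the methyl ester F8 together with its C10 epimers; these are removed by chromatography. LiOH hydrolysis of F8 gives acid 19, where the route is rejoined.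

**Further compounds**

F1 | step 9 | 1-{(6R)-2,6-dimethyl-6-[(TIPS-oxy)methyl]cyclohex-1-en-1-yl}-3-methylidenepentane-1,5-diol (both C1 epimers) | CC(C)[Si](OC[C@]1(C)CCCC(C)=C1C(O)CC(=C)CCO)(C(C)C)C(C)C
F2 | step 9 | (6R)-6-{(6R)-2,6-dimethyl-6-[(TIPS-oxy)methyl]cyclohex-1-en-1-yl}-4-methylideneoxan-2-one | CC(C)[Si](OC[C@]1(C)CCCC(C)=C1[C@H]1CC(=C)CC(=O)O1)(C(C)C)C(C)C
F3 | step 12 | methyl 4β,8,10β-trimethyl-4α-[(TIPS-oxy)methyl]decala-5,8-diene-9-carboxylate | COC(=O)C=1[C@@]2(C)CCC[C@@](C)(CO[Si](C(C)C)(C(C)C)C(C)C)C2=CCC=1C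
F4 | step 12 | methyl 6α-hydroxy-4β,8,10β-trimethyl-4α-[(TIPS-oxy)methyl]-5α-decal-8-ene-9-carboxylate | COC(=O)C=1[C@@]2(C)CCC[C@@](C)(CO[Si](C(C)C)(C(C)C)C(C)C)[C@@H]2[C@@H](O)CC=1C
F5 | step 12 | methyl 8α,9α-epoxy-6α-hydroxy-4β,8β,10β-trimethyl-4α-[(TIPS-oxy)methyl]-5α-decalin-9β-carboxylate | COC(=O)[C@]13[C@@]2(C)CCC[C@@](C)(CO[Si](C(C)C)(C(C)C)C(C)C)[C@@H]2[C@@H](O)C[C@@]1(C)O3
F6 | step 12 | methyl 6α,8α-dihydroxy-4β,8β,10β-trimethyl-4α-[(TIPS-oxy)methyl]-5α-decalin-9β-carboxylate | COC(=O)[C@@H]1[C@@]2(C)CCC[C@@](C)(CO[Si](C(C)C)(C(C)C)C(C)C)[C@@H]2[C@@H](O)C[C@@]1(C)O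
F7 | step 11 | {[(1R)-2-ethenyl-1,3-dimethylcyclohex-2-en-1-yl]methoxy}tri(propan-2-yl)silane | CC(C)[Si](OC[C@]1(C)CCCC(C)=C1C=C)(C(C)C)C(C)C
F8 | step 11 | methyl 4β,10β-dimethyl-8-methylidene-4α-[(TIPS-oxy)methyl]decal-5-ene-9α-carboxylate | COC(=O)[C@H]1[C@@]2(C)CCC[C@@](C)(CO[Si](C(C)C)(C(C)C)C(C)C)C2=CCC1=C
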